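The flavonol is cut through ring C at C4–C4a and O1–C2, so ring A comes from phloroglucinol and everything else from one aroylacetate. The feature exploited is the position of C4a, flanked by the oxygen-bearing carbons C5 and C8a, which are interchangeable in the threefold-symmetric precursor of ring A. A single thermal condensation therefore forms both bonds and closes ring C with no regiochemical choice. Its partner is an ethyl 3-aryl-3-oxopropanoate bearing a benzoate on the alpha carbon (the future O-3) and a 4-benzoyloxy-3-benzyloxyphenyl group. The two oxygens destined for sulfation thus arrive as benzoates; later they are freed together and sulfated, and the benzyl ethers are removed last.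

Key step: step 6

Assumption: compound 9 is a racemate with an enolizable alpha carbon and is therefore written without a stereodescriptor, and the target is taken as the free bis(hydrogen sulfate), so the route ends with a cold proton exchange of its dipotassium salt.

Step 1
Reactants: 1 3,4-dihydroxybenzaldehyde
Product: 2 3-(benzyloxy)-4-hydroxybenzaldehyde
Conditions: NaH (2.1 equiv), DMSO, 20 °C; BnCl (1.0 equiv), 20 °C; aq HCl
Reagents that add atoms: benzyl chloride, ClCc1ccccc1
Why: In the dianion the 3-oxide, which is not conjugated with the para formyl group, is the more nucleophilic oxygen, so one equivalent of halide should etherify O-3 (regioselective Williamson etherification of a catechol dianion).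

Step 2
Reactants: 2 3-(benzyloxy)-4-hydroxybenzaldehyde
Product: 3 4-(benzoyloxy)-3-(benzyloxy)benzaldehyde
Conditions: BzCl, Et3N, DMAP (cat.), CH2Cl2, 0 °C to rt
Reagents that add atoms: benzoyl chloride, O=C(Cl)c1ccccc1
Why: DMAP-catalysed O-acylation of the only free phenol should be clean, and because O-3 is already alkylated no acyl migration between the catechol oxygens can blur the 3-benzyl/4-benzoyl pattern.

Step 3
Reactants: 3 4-(benzoyloxy)-3-(benzyloxy)benzaldehyde
Product: 4 4-(benzoyloxy)-3-(benzyloxy)benzoic acid
Conditions: NaClO2, NaH2PO4, 2-methyl-2-butene, t-BuOH–H2O, rt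
Reagents that add atoms: sodium chlorite, [Na+].[O-]Cl=O
Why: Pinnick oxidation at about pH 4 should convert the aldehyde into the acid without touching the aryl benzoate or the benzyl ether, the alkene scavenging the hypochlorous acid.

Step 4
Reactants: 4 4-(benzoyloxy)-3-(benzyloxy)benzoic acid; 5 potassium ethyl malonate
Product: 8 ethyl 3-[4-(benzoyloxy)-3-(benzyloxy)phenyl]-3-oxopropanoate, via acid chloride 6 (not isolated), via acylmalonic half ester 7 (not isolated)
Conditions: (COCl)2, DMF (cat.), CH2Cl2, rt, evaporate; then 5, MgCl2, Et3N, MeCN, 0 °C to rt; 1 M HCl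
Reagents that add atoms: none
Why: The magnesium enolate of the malonate half ester is C-acylated by the acid chloride and the adduct decarboxylates on acidification (Masamune-type magnesium malonate synthesis of beta-ketoesters), the acid chloride being far more electrophilic than the aryl benzoate, which should survive a short reaction at or below room temperature.

Step 5
Reactants: 8 ethyl 3-[4-(benzoyloxy)-3-(benzyloxy)phenyl]-3-oxopropanoate
Product: 9 ethyl 2-(benzoyloxy)-3-[4-(benzoyloxy)-3-(benzyloxy)phenyl]-3-oxopropanoate (racemic)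
Conditions: NaH (1.0 equiv), THF, 0 °C; (BzO)2, 0 °C to rt; dilute HCl
Reagents that add atoms: dibenzoyl peroxide, O=C(OOC(=O)c1ccccc1)c1ccccc1
Why: The sodium enolate attacks the peroxide O–O bond (electrophilic alpha-benzoyloxylation of a 1,3-dicarbonyl compound), and the new alpha stereocenter forms without control as the racemate, which is immaterial because this carbon becomes the sp2 carbon C3 in step 6.

Step 6
Reactants: 9 ethyl 2-(benzoyloxy)-3-[4-(benzoyloxy)-3-(benzyloxy)phenyl]-3-oxopropanoate (racemic); 10 phloroglucinol
Product: 13 3,4'-di-O-benzoyl-3'-O-benzylquercetin, via aroylketene 11 (not isolated), via C-acylphloroglucinol trione 12 (not isolated)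
Conditions: anhydrous 10 (1.5 equiv), neat melt, 230–240 °C, N2 stream (removes EtOH and H2O), 1–2 h
Reagents that add atoms: none
Why: On heating, the enol form of 9 should expel ethanol to give aroylketene 11, whose ketene carbon is captured by a ring carbon of 10 (directly, or by O-acylation and acyl shift) to give trione 12 and so the C4–C4a bond. A hydroxyl ortho to the new acyl group then adds to the aryl ketone and water is lost, which forms O1–C2 and aromatizes the pyranone. The closest known reaction type is the Mentzer thermal pyrone synthesis from phloroglucinol and aroylacetates, alpha-substituted ones included. Ring C closes by a 6-exo-trig addition of the phenolic oxygen to the ketone carbonyl followed by dehydration; no stereocenter is created and the labile alpha center of 9 disappears. The step needs chromone rather than coumarin formation, which the acid-free melt should secure because the ketene carbon, not the hindered alpha-substituted ketone, is the electrophile that meets the ring carbon, and regiochemistry cannot arise because every carbon of 10 sits between two equivalent hydroxyls. Without acid or base there is no catalyst for benzoyl or benzyl transfer, and the product emerges with a chelated 5-hydroxyl and a free, acidic 7-hydroxyl that the next step can tell apart.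

Step 7
Reactants: 13 3,4'-di-O-benzoyl-3'-O-benzylquercetin
Product: 14 3,4'-di-O-benzoyl-7,3'-di-O-benzylquercetin
Conditions: BnBr (1.1 equiv), K2CO3 (1.1 equiv), DMF, 0 °C to rt
Reagents that add atoms: benzyl bromide, BrCc1ccccc1
Why: Williamson etherification should occur only at the 7-hydroxyl, the most acidic one (a vinylogous acid through the C4 carbonyl), while the 5-hydroxyl is held in a hydrogen bond to O4 and is not ionized by one equivalent of carbonate.

Step 8
Reactants: 14 3,4'-di-O-benzoyl-7,3'-di-O-benzylquercetin
Product: 15 7,3'-di-O-benzylquercetin (free 3-, 5- and 4'-hydroxyls)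
Conditions: NaOMe (4 equiv), MeOH–THF, 0 °C to rt, Ar; 1 M HCl to pH 4
Reagents that add atoms: none
Why: Methoxide should transesterify the enol benzoate at O-3 and the aryl benzoate at O-4' to methyl benzoate (ester methanolysis) while the benzyl ethers are inert, and exclusion of air protects the liberated flavonol from oxidation in base.

Step 9
Reactants: 15 7,3'-di-O-benzylquercetin
Product: 17 dipotassium 7,3'-di-O-benzylquercetin 3,4'-bis(sulfate), via bis(pyridinium) salt 16 (not isolated)
Conditions: SO3·pyridine (excess), pyridine, rt to 45 °C; aq KHCO3; reversed-phase C18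
Reagents that add atoms: sulfur trioxide–pyridine complex, O=S(=O)([O-])[n+]1ccccc1; potassium hydrogen carbonate, [K+].OC(=O)[O-]
Why: O-sulfonation by the SO3–amine complex should take the 3- and 4'-hydroxyls, whereas the 5-hydroxyl, hydrogen bonded to O4 and peri to the carbonyl, is the least nucleophilic and should stay free, and bicarbonate then exchanges pyridinium for potassium.

Step 10
Reactants: 17 dipotassium 7,3'-di-O-benzylquercetin 3,4'-bis(sulfate)
Product: 19 quercetin 3,4'-bis(hydrogen sulfate) (target), via dipotassium quercetin 3,4'-bis(sulfate) 18 (not isolated)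
Conditions: H2 (1 atm), 10% Pd/C, MeOH–H2O, rt; filter; sulfonic acid cation-exchange resin (H+ form), H2O, 0 °C; freeze-dry
Reagents that add atoms: none
Why: Hydrogenolysis of the two benzyl aryl ethers over Pd/C should leave the aryl and enol sulfate anions and the tetrasubstituted C2–C3 double bond untouched, and a brief cold cation exchange then replaces potassium by protons.

Compound list
1 | 3,4-dihydroxybenzaldehyde | O=Cc1ccc(O)c(O)c1 | starting material
2 | 3-(benzyloxy)-4-hydroxybenzaldehyde | O=Cc1ccc(O)c(OCc2ccccc2)c1 | intermediate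
3 | 4-(benzoyloxy)-3-(benzyloxy)benzaldehyde | O=Cc1ccc(OC(=O)c2ccccc2)c(OCc2ccccc2)c1 | intermediate
4 | 4-(benzoyloxy)-3-(benzyloxy)benzoic acid | O=C(O)c1ccc(OC(=O)c2ccccc2)c(OCc2ccccc2)c1 | intermediate
5 | potassium ethyl malonate | CCOC(=O)CC(=O)[O-].[K+] | starting material
6 | 4-(benzoyloxy)-3-(benzyloxy)benzoyl chloride, made in the flask from 4 with oxalyl chloride | O=C(Cl)c1ccc(OC(=O)c2ccccc2)c(OCc2ccccc2)c1 | intermediate
7 | 2-[4-(benzoyloxy)-3-(benzyloxy)benzoyl]-3-ethoxy-3-oxopropanoic acid (racemic, present as its magnesium chelate until acidification) | CCOC(=O)C(C(=O)O)C(=O)c1ccc(OC(=O)c2ccccc2)c(OCc2ccccc2)c1 | intermediate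
8 | ethyl 3-[4-(benzoyloxy)-3-(benzyloxy)phenyl]-3-oxopropanoate | CCOC(=O)CC(=O)c1ccc(OC(=O)c2ccccc2)c(OCc2ccccc2)c1 | intermediate
9 | ethyl 2-(benzoyloxy)-3-[4-(benzoyloxy)-3-(benzyloxy)phenyl]-3-oxopropanoate (racemic, enolizable) | CCOC(=O)C(OC(=O)c1ccccc1)C(=O)c1ccc(OC(=O)c2ccccc2)c(OCc2ccccc2)c1 | intermediate
10 | phloroglucinol (benzene-1,3,5-triol) | Oc1cc(O)cc(O)c1 | starting material
11 | [4-(benzoyloxy)-3-(benzyloxy)benzoyl](benzoyloxy)ketene | O=C=C(OC(=O)c1ccccc1)C(=O)c1ccc(OC(=O)c2ccccc2)c(OCc2ccccc2)c1 | intermediate
12 | 2-(benzoyloxy)-1-[4-(benzoyloxy)-3-(benzyloxy)phenyl]-3-(2,4,6-trihydroxyphenyl)propane-1,3-dione (racemic) | O=C(c1c(O)cc(O)cc1O)C(OC(=O)c1ccccc1)C(=O)c1ccc(OC(=O)c2ccccc2)c(OCc2ccccc2)c1 | intermediate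
13 | 3,4'-di-O-benzoyl-3'-O-benzylquercetin | O=c1c(OC(=O)c2ccccc2)c(-c2ccc(OC(=O)c3ccccc3)c(OCc3ccccc3)c2)oc2cc(O)cc(O)c12 | intermediate
14 | 3,4'-di-O-benzoyl-7,3'-di-O-benzylquercetin | O=c1c(OC(=O)c2ccccc2)c(-c2ccc(OC(=O)c3ccccc3)c(OCc3ccccc3)c2)oc2cc(OCc3ccccc3)cc(O)c12 | intermediate
15 | 7,3'-di-O-benzylquercetin | O=c1c(O)c(-c2ccc(O)c(OCc3ccccc3)c2)oc2cc(OCc3ccccc3)cc(O)c12 | intermediate
16 | bis(pyridinium) 7,3'-di-O-benzylquercetin 3,4'-bis(sulfate) | O=c1c(OS(=O)(=O)[O-])c(-c2ccc(OS(=O)(=O)[O-])c(OCc3ccccc3)c2)oc2cc(OCc3ccccc3)cc(O)c12.c1cc[nH+]cc1.c1cc[nH+]cc1 | intermediate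
17 | dipotassium 7,3'-di-O-benzylquercetin 3,4'-bis(sulfate) | O=c1c(OS(=O)(=O)[O-])c(-c2ccc(OS(=O)(=O)[O-])c(OCc3ccccc3)c2)oc2cc(OCc3ccccc3)cc(O)c12.[K+].[K+] | intermediate
18 | dipotassium quercetin 3,4'-bis(sulfate) | O=c1c(OS(=O)(=O)[O-])c(-c2ccc(OS(=O)(=O)[O-])c(O)c2)oc2cc(O)cc(O)c12.[K+].[K+] | intermediate
19 | quercetin 3,4'-bis(hydrogen sulfate) | O=c1c(OS(=O)(=O)O)c(-c2ccc(OS(=O)(=O)O)c(O)c2)oc2cc(O)cc(O)c12 | target

Total step count: 10. Longest linear sequence: 10 steps (1 to 19); 5 enters at step 4 and 10 at step 6.

Steps most likely to fail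

Step 6. In the 240 °C melt the ring carbon may attack the ketone instead of the ketene carbon (Pechmann-type closure to a coumarin), benzoyl groups may be transferred to phloroglucinol, or the benzyl ether may be cleaved with charring. The fallback uses a ketene precursor that fragments roughly 100 °C lower; it sets out from 4 (through its acid chloride 6, made as in step 4) and comes back at 13. Acid chloride 6 with mono-tert-butyl malonate, MgCl2 and Et3N in MeCN should give, through tert-butyl hydrogen 2-[4-(benzoyloxy)-3-(benzyloxy)benzoyl]malonate F1 (not isolated, decarboxylating on mild acid work-up), tert-butyl 3-[4-(benzoyloxy)-3-(benzyloxy)phenyl]-3-oxopropanoate F2. NaH and dibenzoyl peroxide as in step 5 should then give racemic tert-butyl 2-(benzoyloxy)-3-[4-(benzoyloxy)-3-(benzyloxy)phenyl]-3-oxopropanoate F3. Heated with 10 in refluxing xylene or mesitylene (140–165 °C), F3 should lose tert-butanol to the same ketene 11, a known thermolysis of tert-butyl beta-ketoesters to acylketenes, and 12 then closes to 13 on continued heating.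

Step 9. Sulfation may stop short at the hydrogen-bonded 3-hydroxyl, may spill over to the 5-hydroxyl when forced, and the labile enol sulfate may be lost while polar salts are separated. The fallback carries the sulfates as neutral diesters; it sets out from 15 and comes back at 17. 2,2,2-Trichloroethyl chlorosulfate, Et3N and DMAP in THF should give the chromatographable 7,3'-di-O-benzylquercetin 3,4'-bis(2,2,2-trichloroethyl sulfate) F4, in which completeness and site of sulfation can be checked and corrected on silica. Zinc dust and ammonium formate in methanol should then remove the trichloroethyl groups by reductive fragmentation to give diammonium 7,3'-di-O-benzylquercetin 3,4'-bis(sulfate) F5. Evaporation from aqueous KHCO3 exchanges the cation and returns 17.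

Step 7. Under carbonate the 7-phenoxide may pick up a benzoyl group from O-3 or O-4' of another molecule, or a second alkylation may begin at O-5. The fallback replaces phenoxide alkylation by a neutral redox condensation; it sets out from 13 and comes back at 14. Mitsunobu etherification with benzyl alcohol, PPh3 and DIAD in THF at 0 °C to rt should engage only the most acidic 7-hydroxyl and never builds up a free phenoxide. No new compound arises on this path (F0).

Further compounds
F1 | step 6 | tert-butyl hydrogen 2-[4-(benzoyloxy)-3-(benzyloxy)benzoyl]malonate (racemic, not isolated) | CC(C)(C)OC(=O)C(C(=O)O)C(=O)c1ccc(OC(=O)c2ccccc2)c(OCc2ccccc2)c1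
F2 | step 6 | tert-butyl 3-[4-(benzoyloxy)-3-(benzyloxy)phenyl]-3-oxopropanoate | CC(C)(C)OC(=O)CC(=O)c1ccc(OC(=O)c2ccccc2)c(OCc2ccccc2)c1
F3 | step 6 | tert-butyl 2-(benzoyloxy)-3-[4-(benzoyloxy)-3-(benzyloxy)phenyl]-3-oxopropanoate (racemic) | CC(C)(C)OC(=O)C(OC(=O)c1ccccc1)C(=O)c1ccc(OC(=O)c2ccccc2)c(OCc2ccccc2)c1
F4 | step 9 | 7,3'-di-O-benzylquercetin 3,4'-bis(2,2,2-trichloroethyl sulfate) | O=c1c(OS(=O)(=O)OCC(Cl)(Cl)Cl)c(-c2ccc(OS(=O)(=O)OCC(Cl)(Cl)Cl)c(OCc3ccccc3)c2)oc2cc(OCc3ccccc3)cc(O)c12
F5 | step 9 | diammonium 7,3'-di-O-benzylquercetin 3,4'-bis(sulfate) | O=c1c(OS(=O)(=O)[O-])c(-c2ccc(OS(=O)(=O)[O-])c(OCc3ccccc3)c2)oc2cc(OCc3ccccc3)cc(O)c12.[NH4+].[NH4+]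
F0 | step 7 | none | none
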